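The constants used here belong to no real substance; no experiment stands behind them.

At the earliest times each flask holds starting material, coupling partner and capture agent and has still to form its intermediates, so the first step to run is the loss of starting material to intermediate A, and two chemists read that start differently.

    intermediate A → side product A (k1 = 0.00157 s⁻¹, Ea1 = 96.0 kJ mol⁻¹)
    coupling partner + intermediate B → target (k2 = 0.00165 M⁻¹ s⁻¹, Ea2 = 74.0 kJ mol⁻¹)
    starting material → intermediate A (k3 = 0.00204 s⁻¹, Ea3 = 98.0 kJ mol⁻¹)
    starting material + intermediate C → side product B (k4 = 6.82 × 10⁻⁴ M⁻¹ s⁻¹, Ea4 = 55.0 kJ mol⁻¹)
    intermediate C ⇌ intermediate D (K5 = 0.93, k5 = 0.00151 s⁻¹, Ea5 = 92.0 kJ mol⁻¹, ΔH5 = −58.0 kJ mol⁻¹)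
    coupling partner + intermediate A → intermediate B (k6 = 0.00239 M⁻¹ s⁻¹, Ea6 = 64.0 kJ mol⁻¹)
    capture agent + intermediate B → trapped intermediate (k7 = 0.0181 M⁻¹ s⁻¹, Ea7 = 70.0 kJ mol⁻¹)
    coupling partner + intermediate B ⇌ intermediate C (K8 = 15.9 M⁻¹, k8 = 7.89 × 10⁻⁴ M⁻¹ s⁻¹, Ea8 = 76.0 kJ mol⁻¹, ΔH8 = −1.00 kJ mol⁻¹)
    (constants at 35 °C)

- amber: starting material 1.5 M; coupling partner 1.10 equiv; capture agent 0.150 M; temperature 35 °C; time 10 min
- green: starting material 1.5 M; coupling partner 1.10 equiv; capture agent 0.150 M; temperature 45 °C; time 10 min

* which of these there is most of at the end, counted by the starting material in it, amber (intermediate A / side product A / target / starting material / intermediate B)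
* which of these there is most of at the end, counted by the starting material in it, green (intermediate A / side product A / target / starting material / intermediate B)
* amount of the one of these that there is most of at the end, in percent of the starting material charged, amber
* amount of the one of these that there is most of at the end, in percent of the starting material charged, green

- percent here means starting material units held: one side product B counts as two
- constants are those at 35 °C; use the activation energies and enthalpies for any other temperature

The first chemist turns constants into times at the charged amounts and begins with the starting-material clock, 5.66 min: the half-life of starting material by its first-order loss to intermediate A, in amber. The step that also consumes starting material needs intermediate C, which stands far down the chain, so she lets the clock run by itself. By that clock amber keeps 29.4% of its starting material.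

The second chemist accepts that and draws the opposite conclusion. For him, 70.6% has left, and that is what counts. With coupling partner as charged in amber, treated as pseudo-first-order, intermediate A goes forward with a share of 71.5%. The capture agent can hold 10.0% at most, measured against the starting material charged. If passage is quick, his reckoning puts amber's target at 40.5%, which is more than the starting material left.

She answers with times. In amber, with the other concentrations as charged, intermediate A has a half-life of 2.93 min by its forward step alone, and intermediate B has one of 4.2 min by its step to target alone. Together these are longer than the clock, so she does not take passage as quick, and she expects part of what has left to sit in the intermediates. She commits to starting material on top in amber, at the clock's figure.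

For green she stops short of a number. The loss of intermediate A to side product A has a higher activation energy than its forward step, 96.0 kJ mol⁻¹ against 64.0 kJ mol⁻¹, so she expects the warming in green to favour that loss over that step, and she names side product A for green.

The forecast says starting material at 29.1% (28.3% to 29.6%) for amber and side product A at 45.5% (41% to 50%) for green, where in its words “Starting material is essentially gone”.

The simulation gives amber starting material at 29.2%, close to the clock's 29.4%, with intermediate A at 19.5%, side product A at 17.3%, intermediate B at 12.7% and target at 9.36%. Green ends with side product A at 45.5% and target at 20.3%. So she holds amber. His view has its region later: amber's starting material and side product A stand equal at 12.4 min. Amber read at 40 min has target at 25.6% against starting material at 0.675%, although side product A leads there at 41.4%.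

Amber has not come to rest at 10 min. Run on to 40.0 min, the clock gives 0.748%, and that flask reads 0.675%. By 100 min the clock has run 17.7 half-lives and amber's starting material stands at 0%. Between 10 min and 100 min, amber's side product A goes from 17.3% to 43.4%, its target from 9.36% to 30.5%, and its free coupling partner from 56.8% to 9.85% of its charge. At 100 min, amber's intermediate C holds 6.23% and its intermediate D 5.79%.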